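**Assumption:** the target 9 is planar and achiral, with no stereocentre and no stereogenic double bond. There is no enantiomer to select, and the SMILES is taken as written.

## Retrosynthetic overview
1. 9 ⇒ 4. Open N1–C2 and move the C3 bromine back to C2, giving the 2‑nitro‑β,β‑dibromostyrene 4, in which one CBr2 unit carries both pyrrole‑ring bromines.
2. 4 ⇒ 1 + 2 across C2=C3. C3 is an aldehyde carbon and C2 is at the carboxyl oxidation level (it bears N and Br), so both are natural acceptors.
3. C2 is therefore used with inverted polarity as Ph3P=CBr2, made from CBr4. This ylide acts as a masked carboxyl/acyl anion (d1 donor).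
4. Ring order: the benzene ring is bought with the 6‑Br in place. The pyrrole ring is the only ring formed, in step 2.

## Route

**Step 1**
Reactants: 1 4‑bromo‑2‑nitrobenzaldehyde; 2 carbon tetrabromide
Product: 4 4‑bromo‑1‑(2,2‑dibromoethenyl)‑2‑nitrobenzene, via dibromomethylene ylide 3 (not isolated)
Conditions: CBr4 (1.5 equiv), PPh3 (3.0 equiv), CH2Cl2, 0 °C, 1 h; hexane, silica plug
Reagents that add atoms: carbon tetrabromide (2), BrC(Br)(Br)Br
Why: Ramirez dibromoolefination (first stage of the Corey–Fuchs sequence): halophilic attack of PPh3 on CBr4 turns a carbon at the CO2 oxidation level into the nucleophilic ylide 3, a masked acyl/carboxyl anion, which adds to the electrophilic aldehyde carbon of 1 and collapses Wittig‑fashion; ArNO2 and ArBr are inert at 0 °C, and no E/Z or stereocentre issue arises because the new alkene terminus carries two identical Br atoms.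

**Step 2**
Reactants: 4 4‑bromo‑1‑(2,2‑dibromoethenyl)‑2‑nitrobenzene
Product: 9 2,3,6‑tribromo‑1H‑indole, via nitrosostyrene 5 (not isolated), via 2H‑indole N‑oxide 6 (not isolated), via 3H‑indole N‑oxide 7 (not isolated), via N‑hydroxyindole 8 (not isolated)
Conditions: MoO2Cl2(dmf)2 (5 mol %), PPh3 (2.2 equiv), degassed PhMe (0.05 M), 110 °C, N2, dark; fast chromatography on Et3N‑deactivated silica, store cold under Ar
Reagents that add atoms: none
Why: Proposed new method: Mo‑catalysed oxygen transfer to PPh3 takes the nitro group to nitroso 5, which closes by a five‑atom 6π electrocyclisation onto the CBr2 terminus to give the non‑aromatic 6; because C2 of 6 bears no H, the benzene ring can only be regained by a suprafacial 1,2‑ ([1,5]‑) shift of bromine through a bromonium‑like bridged transition state to 7 (transient racemic C3), whose C3–H tautomerises to 8 before the second PPh3 removes the last oxygen; the closest known reaction type is the Cadogan–Sundberg reductive cyclisation of β,β‑disubstituted 2‑nitrostyrenes, which gives 2,3‑disubstituted indoles by the same C2→C3 migration (known for alkyl, aryl and acyl groups, not yet for halogen), and the aprotic medium keeps water from intercepting the shift; no stereocentre remains in 9.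

## Compound list
1 | 4‑bromo‑2‑nitrobenzaldehyde | O=Cc1ccc(Br)cc1[N+](=O)[O-] | starting material
2 | carbon tetrabromide | BrC(Br)(Br)Br | starting material
3 | (dibromomethylidene)triphenylphosphorane | BrC(Br)=P(c1ccccc1)(c1ccccc1)c1ccccc1 | intermediate
4 | 4‑bromo‑1‑(2,2‑dibromoethenyl)‑2‑nitrobenzene | BrC(Br)=Cc1ccc(Br)cc1[N+](=O)[O-] | intermediate
5 | 4‑bromo‑1‑(2,2‑dibromoethenyl)‑2‑nitrosobenzene | BrC(Br)=Cc1ccc(Br)cc1N=O | intermediate
6 | 2,2,6‑tribromo‑2H‑indole 1‑oxide | BrC1(Br)C=C2C=CC(Br)=CC2=[N+]1[O-] | intermediate
7 | 2,3,6‑tribromo‑3H‑indole 1‑oxide (racemic, transient) | BrC1C(Br)=[N+]([O-])c2cc(Br)ccc12 | intermediate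
8 | 2,3,6‑tribromo‑1H‑indol‑1‑ol | On1c(Br)c(Br)c2ccc(Br)cc12 | intermediate
9 | 2,3,6‑tribromo‑1H‑indole | Brc1ccc2c(Br)c(Br)[nH]c2c1 | target

## Count and risks
Total steps: 2. Longest linear sequence: 2. The route has only two steps, so both are ranked and there is no third.

**Risk 1, step 2 (high).**
- Halogen migration in this manifold has no precedent.
- PPh3 could strip a "positive" bromine from 6 or 7.
- N–H 2,3‑dibromoindoles are sensitive to heat, acid and light.

The fallback sets out from 4 and replaces the nitroso/migration logic with a polar ring closure followed by late electrophilic bromination. Chemoselective nitro reduction (SnCl2·2H2O, EtOH, 70 °C) gives 5‑bromo‑2‑(2,2‑dibromoethenyl)aniline F1. Intramolecular Pd(0)‑catalysed C–N coupling follows (Pd(PtBu3)2 5 mol %, K2CO3, PhMe, 100 °C). With this bulky ligand oxidative addition is reversible, so the remaining C–Br bonds survive and the product is 2,6‑dibromo‑1H‑indole F2. NBS (1.0 equiv, THF, −78 to 0 °C) then brominates the nucleophilic C3, and the sequence returns to the route at 9. If step 2 merely loses one bromine, its product is F2 and it joins this sequence at that point.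

**Risk 2, step 1 (low).**
- The excess phosphine and Ph3PO burden may complicate isolation.
- The yield could erode with this electron‑poor, ortho‑substituted aldehyde.

The fallback sets out from 1 and reverses the polarity of the aldehyde carbon instead. Condensation with N2H4·H2O (DMSO, rt) gives (E)‑(4‑bromo‑2‑nitrobenzylidene)hydrazine F3. This N‑unsubstituted hydrazone is a carbon donor (diazo/aza‑enamine type). Under copper‑catalysed olefination with 2 (CuCl 10 mol %, aq NH3, DMSO, rt) it loses nitrogen, and the sequence returns to the route at 4.

## Further compounds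
F1 | step 2 | 5‑bromo‑2‑(2,2‑dibromoethenyl)aniline | Nc1cc(Br)ccc1C=C(Br)Br
F2 | step 2 | 2,6‑dibromo‑1H‑indole | Brc1ccc2cc(Br)[nH]c2c1
F3 | step 1 | (E)‑(4‑bromo‑2‑nitrobenzylidene)hydrazine | N/N=C/c1ccc(Br)cc1[N+](=O)[O-]
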